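**Retrosynthetic overview**

1. Numbering is that of eremophilane (ring A = C1–C5 and C10, ring B = C5–C10). The enabling feature is the O‑acylated acyloin in ring B: ketone C8 sits next to the acyloxy carbinol C9, so C9 is an aldehyde carbon that already carries its ester and C8 is an acyl carbon.
2. Last disconnection, C8–C9: target ⇒ C9 aldehyde on C10 + C8 S‑ethyl thioester on the C5 side chain + (2E)‑3‑methylpent‑2‑enoyl bromide. Aldehyde and acyl bromide merge to a 1‑bromoalkyl ester; zinc and then palladium close ring B.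
3. C7: enantioselective α‑isopropenylation of the C8 aldehyde (Cu(OAc)2 with a chiral amine). C6–C8: hydroformylation of a vinyl group on C5.
4. C5, C4, C3: conjugate additions (methyl, then vinyl anti to the C10 substituent) to an enone from a desymmetrised 4‑substituted cyclohexanone, then C4 methylation, thermodynamic ketone reduction and angeloylation.
5. Ring order: ring A is bought as the cyclohexanone and only decorated; ring B is formed last, in the step that also delivers the C8 ketone, the C9 ester and the C9 configuration.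

Key step: step 15

Assumption: angelic acid, (2E)‑3‑methylpent‑2‑enoic acid and isopropenylboronic acid are taken as commercial, geometrically pure materials.

**Route**

Step 1
Reactants: 1 4-(hydroxymethyl)cyclohexan-1-one
Product: 2 4-({[tert-butyl(dimethyl)silyl]oxy}methyl)cyclohexan-1-one
Conditions: TBSCl, imidazole, DMF, 25 °C
Reagents that add atoms: tert-butyl(chloro)dimethylsilane, CC(C)(C)[Si](C)(C)Cl
Why: Standard silylation of a primary alcohol gives a group that should survive the organometallic, dissolving-metal and oxidative steps and is removed by fluoride late in the route; no stereocentre is formed.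

Step 2
Reactants: 2 4-({[tert-butyl(dimethyl)silyl]oxy}methyl)cyclohexan-1-one
Product: 4 (4R)-4-({[tert-butyl(dimethyl)silyl]oxy}methyl)cyclohex-2-en-1-one, via trimethylsilyl enol ether 3 (not isolated)
Conditions: lithium (S,S)-bis(1-phenylethyl)amide (from the amine and n-BuLi), TMSCl (internal quench), THF, −100 °C; then Pd(OAc)2 (10 mol%), O2 (1 atm), DMSO, 25 °C
Reagents that add atoms: none
Why: Enantioselective deprotonation of a 4-substituted cyclohexanone by a chiral lithium amide removes one of the two enantiotopic axial α-hydrogens and so fixes C10 (R expected for this base enantiomer by analogy with 4-alkylcyclohexanones), and Saegusa–Ito oxidation of the enol silane then gives the enone without touching that centre.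

Step 3
Reactants: 4 (4R)-4-({[tert-butyl(dimethyl)silyl]oxy}methyl)cyclohex-2-en-1-one
Product: 6 (4R)-4-({[tert-butyl(dimethyl)silyl]oxy}methyl)-3-methylcyclohex-2-en-1-one, via methylated trimethylsilyl enol ether 5 (not isolated)
Conditions: MeMgBr, CuBr·SMe2 (5 mol%), TMSCl, THF, −78 °C; then Pd(OAc)2 (10 mol%), O2 (1 atm), DMSO, 25 °C
Reagents that add atoms: methylmagnesium bromide, C[Mg]Br
Why: Copper-catalysed conjugate addition with silyl trapping followed by a second Saegusa–Ito oxidation installs the C5 methyl group as a β-methyl enone; the transient C5 stereocentre (methyl anti to the C10 substituent) is erased again.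

Step 4
Reactants: 6 (4R)-4-({[tert-butyl(dimethyl)silyl]oxy}methyl)-3-methylcyclohex-2-en-1-one
Product: 7 tert-butyl({(1R,2S)-2-ethenyl-2-methyl-4-[(trimethylsilyl)oxy]cyclohex-3-en-1-yl}methoxy)dimethylsilane
Conditions: vinylmagnesium bromide, CuBr·SMe2 (10 mol%), TMSCl, HMPA, THF, −78 °C; Et3N, pentane work-up
Reagents that add atoms: vinylmagnesium bromide, C=C[Mg]Br; chlorotrimethylsilane, C[Si](C)(C)Cl
Why: Silyl-chloride-accelerated copper-catalysed conjugate addition to the β,β-disubstituted enone creates the C5 quaternary centre, the vinyl group entering anti to the pseudoaxial C10 silyloxymethyl group (trans rule for 4-substituted cyclohexenones) so that the C5 methyl ends cis to C9, and the enolate is stored regiospecifically as its silyl enol ether.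

Step 5
Reactants: 7 tert-butyl({(1R,2S)-2-ethenyl-2-methyl-4-[(trimethylsilyl)oxy]cyclohex-3-en-1-yl}methoxy)dimethylsilane
Product: 10 (2R,3S,4R)-4-({[tert-butyl(dimethyl)silyl]oxy}methyl)-3-ethenyl-2,3-dimethylcyclohexan-1-one, via lithium enolate 8 (not isolated), via C4-epimeric ketone 9 (not isolated)
Conditions: MeLi, THF, 0 °C; MeI, HMPA, −78 → 0 °C; then NaOMe, MeOH, 25 °C
Reagents that add atoms: iodomethane, CI
Why: Regiospecific enolate generation from the enol silane and C-methylation place the methyl group on C4 (alkylation is expected mainly anti to the axial C5 methyl, giving 9), and base equilibration of this α-centre should then favour 10, in which the C4 methyl is equatorial and cis to the C5 methyl and avoids two 1,3-diaxial contacts; the minor epimer is returned to the equilibration.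

Step 6
Reactants: 10 (2R,3S,4R)-4-({[tert-butyl(dimethyl)silyl]oxy}methyl)-3-ethenyl-2,3-dimethylcyclohexan-1-one
Product: 11 (1R,2R,3S,4R)-4-({[tert-butyl(dimethyl)silyl]oxy}methyl)-3-ethenyl-2,3-dimethylcyclohexan-1-ol
Conditions: Li, NH3(l), THF, −78 °C; then MeOH; NH4Cl
Reagents that add atoms: none
Why: Dissolving-metal reduction of the cyclohexanone is thermodynamically controlled and should give the equatorial C3 alcohol (3α, trans to the C4 methyl), because the axial epimer suffers a 1,3-diaxial contact with the C5 methyl, while the isolated vinyl group and the silyl ether are inert.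

Step 7
Reactants: 11 (1R,2R,3S,4R)-4-({[tert-butyl(dimethyl)silyl]oxy}methyl)-3-ethenyl-2,3-dimethylcyclohexan-1-ol; 12 angelic acid, (2Z)-2-methylbut-2-enoic acid
Product: 14 (1R,2R,3S,4R)-4-({[tert-butyl(dimethyl)silyl]oxy}methyl)-3-ethenyl-2,3-dimethylcyclohexyl (2Z)-2-methylbut-2-enoate, via angelic 2,4,6-trichlorobenzoic anhydride 13 (not isolated)
Conditions: 12, 2,4,6-trichlorobenzoyl chloride, Et3N, toluene, 25 °C; then 11, toluene, 80 °C
Reagents that add atoms: angelic acid, C/C=C(/C)C(=O)O
Why: Acylation by the preformed mixed anhydride (Yamaguchi-type esterification run without DMAP) esterifies the hindered secondary alcohol with retention at C3 and should avoid Z-to-E isomerisation of the angelate, at a stage where no base-sensitive ketone is present.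

Step 8
Reactants: 14 (1R,2R,3S,4R)-4-({[tert-butyl(dimethyl)silyl]oxy}methyl)-3-ethenyl-2,3-dimethylcyclohexyl (2Z)-2-methylbut-2-enoate
Product: 15 (1R,2R,3S,4R)-4-({[tert-butyl(dimethyl)silyl]oxy}methyl)-2,3-dimethyl-3-(3-oxopropyl)cyclohexyl (2Z)-2-methylbut-2-enoate
Conditions: Rh(acac)(CO)2 (1 mol%), Xantphos [4,5-bis(diphenylphosphino)-9,9-dimethylxanthene] (2 mol%), CO/H2 (1:1, 20 bar), toluene, 80 °C
Reagents that add atoms: carbon monoxide, [C-]#[O+]
Why: Rhodium-catalysed hydroformylation of a vinyl group on a quaternary carbon can only give the linear aldehyde, which supplies C8 in one step while the trisubstituted conjugated angelate alkene should not react; no stereocentre is formed.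

Step 9
Reactants: 15 (1R,2R,3S,4R)-4-({[tert-butyl(dimethyl)silyl]oxy}methyl)-2,3-dimethyl-3-(3-oxopropyl)cyclohexyl (2Z)-2-methylbut-2-enoate; 16 isopropenylboronic acid (prop-1-en-2-ylboronic acid)
Product: 17 (1R,2R,3S,4R)-4-({[tert-butyl(dimethyl)silyl]oxy}methyl)-3-[(2S)-2-formyl-3-methylbut-3-en-1-yl]-2,3-dimethylcyclohexyl (2Z)-2-methylbut-2-enoate
Conditions: 16, Cu(OAc)2 (30 mol%), 5-benzyl-2-tert-butyl-3-methylimidazolidin-4-one trifluoroacetate (20 mol%, the enantiomer that gives 7S), 4 Å molecular sieves, O2 (1 atm), EtOAc, 23 °C; used directly in step 10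
Reagents that add atoms: isopropenylboronic acid, CC(=C)B(O)O
Why: Enantioselective α-alkenylation of an aldehyde with an alkenylboronic acid by combined copper and enamine catalysis (oxidative coupling of the chiral enamine with a copper-bound alkenyl group) forms the C7–C11 bond, and since the existing stereocentres are remote the imidazolidinone alone should control the new C7 centre (S).

Step 10
Reactants: 17 (1R,2R,3S,4R)-4-({[tert-butyl(dimethyl)silyl]oxy}methyl)-3-[(2S)-2-formyl-3-methylbut-3-en-1-yl]-2,3-dimethylcyclohexyl (2Z)-2-methylbut-2-enoate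
Product: 18 (1R,2R,3S,4R)-4-({[tert-butyl(dimethyl)silyl]oxy}methyl)-3-[(2S)-2-carboxy-3-methylbut-3-en-1-yl]-2,3-dimethylcyclohexyl (2Z)-2-methylbut-2-enoate
Conditions: NaClO2, NaH2PO4, 2-methyl-2-butene, t-BuOH/H2O, 0 °C
Reagents that add atoms: sodium chlorite, [Na+].[O-]Cl=O
Why: Pinnick oxidation under buffered, non-basic conditions converts the configurationally labile β,γ-unsaturated aldehyde at once into the more robust acid and should neither epimerise C7 nor move the double bond, the scavenger protecting the isopropenyl group from hypochlorite.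

Step 11
Reactants: 18 (1R,2R,3S,4R)-4-({[tert-butyl(dimethyl)silyl]oxy}methyl)-3-[(2S)-2-carboxy-3-methylbut-3-en-1-yl]-2,3-dimethylcyclohexyl (2Z)-2-methylbut-2-enoate
Product: 19 (1R,2R,3S,4R)-4-({[tert-butyl(dimethyl)silyl]oxy}methyl)-3-{(2S)-2-[(ethylsulfanyl)carbonyl]-3-methylbut-3-en-1-yl}-2,3-dimethylcyclohexyl (2Z)-2-methylbut-2-enoate
Conditions: EtSH, EDC·HCl [1-ethyl-3-(3-dimethylaminopropyl)carbodiimide hydrochloride], HOBt, CH2Cl2, 0 → 25 °C
Reagents that add atoms: ethanethiol, CCS
Why: Carbodiimide thioesterification gives the S-ethyl thioester, an acyl donor that is inert to fluoride, periodinane, acyl bromide and zinc but reacts with zerovalent palladium; DMAP is left out to protect C7.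

Step 12
Reactants: 19 (1R,2R,3S,4R)-4-({[tert-butyl(dimethyl)silyl]oxy}methyl)-3-{(2S)-2-[(ethylsulfanyl)carbonyl]-3-methylbut-3-en-1-yl}-2,3-dimethylcyclohexyl (2Z)-2-methylbut-2-enoate
Product: 20 (1R,2R,3S,4R)-3-{(2S)-2-[(ethylsulfanyl)carbonyl]-3-methylbut-3-en-1-yl}-4-(hydroxymethyl)-2,3-dimethylcyclohexyl (2Z)-2-methylbut-2-enoate
Conditions: HF·pyridine, pyridine, THF, 0 °C
Reagents that add atoms: none
Why: Fluoride-induced desilylation frees the C9 primary alcohol while the ester, the unactivated thioester and the alkenes should stay untouched.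

Step 13
Reactants: 20 (1R,2R,3S,4R)-3-{(2S)-2-[(ethylsulfanyl)carbonyl]-3-methylbut-3-en-1-yl}-4-(hydroxymethyl)-2,3-dimethylcyclohexyl (2Z)-2-methylbut-2-enoate
Product: 21 (1R,2R,3R,4R)-3-{(2S)-2-[(ethylsulfanyl)carbonyl]-3-methylbut-3-en-1-yl}-4-formyl-2,3-dimethylcyclohexyl (2Z)-2-methylbut-2-enoate
Conditions: Dess–Martin periodinane, NaHCO3, CH2Cl2, 0 → 25 °C
Reagents that add atoms: none
Why: Dess–Martin oxidation under buffered neutral conditions gives the C9 aldehyde and should not epimerise the adjacent C10 centre or oxidise the thioester sulfur (the descriptor at the quaternary carbon changes only through the priority rules).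

Step 14
Reactants: 22 (2E)-3-methylpent-2-enoic acid
Product: 23 (2E)-3-methylpent-2-enoyl bromide
Conditions: (COBr)2, DMF (cat.), CH2Cl2, 0 °C; volatiles removed, used at once
Reagents that add atoms: oxalyl bromide, O=C(Br)C(=O)Br
Why: Conversion of the acid into its acyl bromide with oxalyl bromide under Vilsmeier-type catalysis runs cold and without base, which should keep the 2E geometry.

Step 15
Reactants: 21 (1R,2R,3R,4R)-3-{(2S)-2-[(ethylsulfanyl)carbonyl]-3-methylbut-3-en-1-yl}-4-formyl-2,3-dimethylcyclohexyl (2Z)-2-methylbut-2-enoate; 23 (2E)-3-methylpent-2-enoyl bromide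
Product: 26 (3R,4R,5R,7S,9S,10R)-3-[(2Z)-2-methylbut-2-enoyloxy]-9-[(2E)-3-methylpent-2-enoyloxy]eremophil-11-en-8-one (CNP0301161.1), via 1-bromoalkyl ester 24 (not isolated), via α-acyloxyalkylzinc bromide 25 (not isolated)
Conditions: 23 (1.2 equiv), ZnBr2 (5 mol%), CH2Cl2, −20 °C; solvent exchanged; Zn dust (activated), LiCl, THF, 0 °C; then PdCl2(PPh3)2 (5 mol%), THF, 25 °C, high dilution (0.005 M)
Reagents that add atoms: (2E)-3-methylpent-2-enoyl bromide, CC/C(C)=C/C(=O)Br
Why: Proposed new method: the acyl bromide adds across the C9 aldehyde under ZnBr2 catalysis to a 1-bromoalkyl ester, zinc inserts into this activated C–Br bond to give a carbonyl-chelated α-acyloxyalkylzinc, zerovalent palladium inserts into the C8–S bond of the thioester, and transmetalation followed by reductive elimination joins C9 to C8. The closest known reaction types are the preparation of α-acyloxyalkylzinc and -copper reagents from aldehyde-derived 1-bromoalkyl esters with their acylation by acid chlorides, and the palladium-catalysed ketone synthesis from thioesters and alkylzinc halides (Fukuyama coupling); untested is their intramolecular union. Ring B closes as a six-membered ring by 6-exo-trig acyl substitution, through a seven-membered acyl(alkyl)palladacycle. C9 is the only new stereocentre: the organozinc epimerises freely, and the chair-like ring-closing geometry with the acyloxy group equatorial is favoured because an axial C9 substituent would meet the axial C5 methyl group in a 1,3-diaxial contact, so the 9S (9α) ester should result, which is also the more stable epimer. The step needs chemoselectivity among three carbonyl derivatives and three alkenes and ring closure instead of oligomerisation: the acyl bromide reacts only with the aldehyde, zinc only with the α-acyloxy bromide, palladium only with the thioester, base is absent so that C7 and C10 keep their configuration, and high dilution secures cyclisation. In one operation the step forms the C8–C9 bond and ring B, sets C9, uncovers the C8 ketone and installs the C9 ester, so no later oxidation-state or protecting-group change is needed.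

**Compound list**

1 | 4-(hydroxymethyl)cyclohexan-1-one | O=C1CCC(CO)CC1 | starting material
2 | 4-({[tert-butyl(dimethyl)silyl]oxy}methyl)cyclohexan-1-one | CC(C)(C)[Si](C)(C)OCC1CCC(=O)CC1 | intermediate
3 | tert-butyl(dimethyl)({(1R)-4-[(trimethylsilyl)oxy]cyclohex-3-en-1-yl}methoxy)silane | CC(C)(C)[Si](C)(C)OC[C@@H]1CCC(O[Si](C)(C)C)=CC1 | intermediate
4 | (4R)-4-({[tert-butyl(dimethyl)silyl]oxy}methyl)cyclohex-2-en-1-one | CC(C)(C)[Si](C)(C)OC[C@@H]1CCC(=O)C=C1 | intermediate
5 | tert-butyl(dimethyl)({(1R,2S)-2-methyl-4-[(trimethylsilyl)oxy]cyclohex-3-en-1-yl}methoxy)silane | CC(C)(C)[Si](C)(C)OC[C@@H]1CCC(O[Si](C)(C)C)=C[C@H]1C | intermediate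
6 | (4R)-4-({[tert-butyl(dimethyl)silyl]oxy}methyl)-3-methylcyclohex-2-en-1-one | CC(C)(C)[Si](C)(C)OC[C@@H]1CCC(=O)C=C1C | intermediate
7 | tert-butyl({(1R,2S)-2-ethenyl-2-methyl-4-[(trimethylsilyl)oxy]cyclohex-3-en-1-yl}methoxy)dimethylsilane | CC(C)(C)[Si](C)(C)OC[C@@H]1CCC(O[Si](C)(C)C)=C[C@@]1(C)C=C | intermediate
8 | lithium (3S,4R)-4-({[tert-butyl(dimethyl)silyl]oxy}methyl)-3-ethenyl-3-methylcyclohex-1-en-1-olate | [Li+].CC(C)(C)[Si](C)(C)OC[C@@H]1CCC([O-])=C[C@@]1(C)C=C | intermediate
9 | (2S,3S,4R)-4-({[tert-butyl(dimethyl)silyl]oxy}methyl)-3-ethenyl-2,3-dimethylcyclohexan-1-one (C4 epimer, methyl trans to the C5 methyl) | CC(C)(C)[Si](C)(C)OC[C@@H]1CCC(=O)[C@@H](C)[C@@]1(C)C=C | intermediate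
10 | (2R,3S,4R)-4-({[tert-butyl(dimethyl)silyl]oxy}methyl)-3-ethenyl-2,3-dimethylcyclohexan-1-one | CC(C)(C)[Si](C)(C)OC[C@@H]1CCC(=O)[C@H](C)[C@@]1(C)C=C | intermediate
11 | (1R,2R,3S,4R)-4-({[tert-butyl(dimethyl)silyl]oxy}methyl)-3-ethenyl-2,3-dimethylcyclohexan-1-ol | CC(C)(C)[Si](C)(C)OC[C@@H]1CC[C@@H](O)[C@H](C)[C@@]1(C)C=C | intermediate
12 | angelic acid, (2Z)-2-methylbut-2-enoic acid | C/C=C(/C)C(=O)O | starting material
13 | (2Z)-2-methylbut-2-enoic 2,4,6-trichlorobenzoic anhydride | O=C(OC(=O)/C(C)=C\C)c1c(Cl)cc(Cl)cc1Cl | intermediate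
14 | (1R,2R,3S,4R)-4-({[tert-butyl(dimethyl)silyl]oxy}methyl)-3-ethenyl-2,3-dimethylcyclohexyl (2Z)-2-methylbut-2-enoate | CC(C)(C)[Si](C)(C)OC[C@@H]1CC[C@@H](OC(=O)/C(C)=C\C)[C@H](C)[C@@]1(C)C=C | intermediate
15 | (1R,2R,3S,4R)-4-({[tert-butyl(dimethyl)silyl]oxy}methyl)-2,3-dimethyl-3-(3-oxopropyl)cyclohexyl (2Z)-2-methylbut-2-enoate | CC(C)(C)[Si](C)(C)OC[C@@H]1CC[C@@H](OC(=O)/C(C)=C\C)[C@H](C)[C@@]1(C)CCC=O | intermediate
16 | isopropenylboronic acid (prop-1-en-2-ylboronic acid) | CC(=C)B(O)O | starting material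
17 | (1R,2R,3S,4R)-4-({[tert-butyl(dimethyl)silyl]oxy}methyl)-3-[(2S)-2-formyl-3-methylbut-3-en-1-yl]-2,3-dimethylcyclohexyl (2Z)-2-methylbut-2-enoate | CC(C)(C)[Si](C)(C)OC[C@@H]1CC[C@@H](OC(=O)/C(C)=C\C)[C@H](C)[C@@]1(C)C[C@@H](C(C)=C)C=O | intermediate
18 | (1R,2R,3S,4R)-4-({[tert-butyl(dimethyl)silyl]oxy}methyl)-3-[(2S)-2-carboxy-3-methylbut-3-en-1-yl]-2,3-dimethylcyclohexyl (2Z)-2-methylbut-2-enoate | CC(C)(C)[Si](C)(C)OC[C@@H]1CC[C@@H](OC(=O)/C(C)=C\C)[C@H](C)[C@@]1(C)C[C@@H](C(C)=C)C(=O)O | intermediate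
19 | (1R,2R,3S,4R)-4-({[tert-butyl(dimethyl)silyl]oxy}methyl)-3-{(2S)-2-[(ethylsulfanyl)carbonyl]-3-methylbut-3-en-1-yl}-2,3-dimethylcyclohexyl (2Z)-2-methylbut-2-enoate | CC(C)(C)[Si](C)(C)OC[C@@H]1CC[C@@H](OC(=O)/C(C)=C\C)[C@H](C)[C@@]1(C)C[C@@H](C(C)=C)C(=O)SCC | intermediate
20 | (1R,2R,3S,4R)-3-{(2S)-2-[(ethylsulfanyl)carbonyl]-3-methylbut-3-en-1-yl}-4-(hydroxymethyl)-2,3-dimethylcyclohexyl (2Z)-2-methylbut-2-enoate | OC[C@@H]1CC[C@@H](OC(=O)/C(C)=C\C)[C@H](C)[C@@]1(C)C[C@@H](C(C)=C)C(=O)SCC | intermediate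
21 | (1R,2R,3R,4R)-3-{(2S)-2-[(ethylsulfanyl)carbonyl]-3-methylbut-3-en-1-yl}-4-formyl-2,3-dimethylcyclohexyl (2Z)-2-methylbut-2-enoate | O=C[C@@H]1CC[C@@H](OC(=O)/C(C)=C\C)[C@H](C)[C@@]1(C)C[C@@H](C(C)=C)C(=O)SCC | intermediate
22 | (2E)-3-methylpent-2-enoic acid | CC/C(C)=C/C(=O)O | starting material
23 | (2E)-3-methylpent-2-enoyl bromide | CC/C(C)=C/C(=O)Br | intermediate
24 | 1-bromoalkyl (2E)-3-methylpent-2-enoate formed at the formyl carbon (C9) of 21, both C9 epimers | CC/C(C)=C/C(=O)OC(Br)[C@@H]1CC[C@@H](OC(=O)/C(C)=C\C)[C@H](C)[C@@]1(C)C[C@@H](C(C)=C)C(=O)SCC | intermediate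
25 | α-acyloxyalkylzinc bromide from 24 (zinc on C9, configurationally labile) | CC/C(C)=C/C(=O)OC([Zn]Br)[C@@H]1CC[C@@H](OC(=O)/C(C)=C\C)[C@H](C)[C@@]1(C)C[C@@H](C(C)=C)C(=O)SCC | intermediate
26 | (3R,4R,5R,7S,9S,10R)-3-[(2Z)-2-methylbut-2-enoyloxy]-9-[(2E)-3-methylpent-2-enoyloxy]eremophil-11-en-8-one (CNP0301161.1) | C=C(C)[C@@H]1C[C@]2(C)[C@@H](C)[C@H](OC(=O)/C(C)=C\C)CC[C@H]2[C@H](OC(=O)/C=C(\C)CC)C1=O | target

**Step count and risks**

Total step count: 15. Longest linear sequence: 14 (steps 1–13 and 15; step 14 makes the acyl bromide).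

Steps most likely to fail:

1. Step 15 (Proposed new method). Transfer of the α-acyloxyalkyl group from zinc to the acylpalladium may be too slow, so that protonolysis, β-hydride elimination to an enol ester or intermolecular coupling takes over; Lewis-acid enolisation of the C9 aldehyde could also erode C10. Fallback with known chemistry: it sets out from 17 and returns at 26. HF·pyridine removes the silyl group to give the hydroxy aldehyde F1, and Dess–Martin oxidation gives the dialdehyde F2. SmI2 in THF with t-BuOH at −78 °C closes ring B by pinacol coupling; samarium chelation of both ketyl oxygens should give the cis-diol F3, with the C9 hydroxyl equatorial (anti to the axial C5 methyl) and the C8 hydroxyl axial. The more accessible equatorial C9 hydroxyl is esterified with 22 (EDC·HCl, catalytic DMAP, 0 °C) to the C9 monoester F4, and Dess–Martin oxidation of the axial C8 alcohol gives 26.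

2. Step 9. Catalyst control at C7 may be insufficient, and the β,γ-unsaturated aldehyde may lose its configuration or shift its double bond into conjugation before it is oxidised. Fallback: it sets out from 15 and returns at 18. Pinnick oxidation gives the acid F5; pivaloyl chloride/Et3N and lithiated (4R)-4-benzyloxazolidin-2-one give the imide F6. Evans acylation (LDA, THF, −78 °C, then acetyl chloride; attack anti to the benzyl group of the chelated Z-enolate) gives the β-keto imide F7 with 7S configuration. Non-basic methylenation of the ketone (Zn, CH2Br2, TiCl4) gives the isopropenyl imide F8, and LiOH/H2O2 removes the auxiliary to give 18.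

3. Step 5. Alkylation is expected from the face that gives the wrong C4 epimer, the equilibrium may not favour 10 strongly enough, and over-methylation is possible. Fallback: it sets out from 7 and returns at 10. Dimethyl(methylidene)ammonium iodide gives the Mannich base F9, MeI gives the quaternary ammonium iodide F10, and NaHCO3 eliminates trimethylamine to give the α-methylene ketone F11. Conjugate reduction with lithium tri-sec-butylborohydride (THF, −78 °C) and protonation of the enolate with 2,6-di-tert-butyl-4-methylphenol from the face anti to the axial C5 methyl should give 10 under kinetic control.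

**Further compounds**

F1 | step 15 | (1R,2R,3S,4R)-3-[(2S)-2-formyl-3-methylbut-3-en-1-yl]-4-(hydroxymethyl)-2,3-dimethylcyclohexyl (2Z)-2-methylbut-2-enoate | OC[C@@H]1CC[C@@H](OC(=O)/C(C)=C\C)[C@H](C)[C@@]1(C)C[C@@H](C(C)=C)C=O
F2 | step 15 | dialdehyde: 4-formyl analogue of F1 (C8 and C9 both aldehydes, configuration unchanged) | O=C[C@@H]1CC[C@@H](OC(=O)/C(C)=C\C)[C@H](C)[C@@]1(C)C[C@@H](C(C)=C)C=O
F3 | step 15 | (3R,4R,5R,7S,8R,9S,10R)-8,9-dihydroxyeremophil-11-en-3-yl (2Z)-2-methylbut-2-enoate (8α,9α-cis-diol) | O[C@H]1[C@@H]2CC[C@@H](OC(=O)/C(C)=C\C)[C@H](C)[C@@]2(C)C[C@@H](C(C)=C)[C@H]1O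
F4 | step 15 | 8α-hydroxy-9α-[(2E)-3-methylpent-2-enoyloxy] analogue of 26 (C9 monoester of F3) | CC/C(C)=C/C(=O)O[C@H]1[C@@H]2CC[C@@H](OC(=O)/C(C)=C\C)[C@H](C)[C@@]2(C)C[C@@H](C(C)=C)[C@H]1O
F5 | step 9 | 3-[(1S,2R,3R,6R)-ring of 15]propanoic acid (aldehyde of 15 oxidised to the acid) | CC(C)(C)[Si](C)(C)OC[C@@H]1CC[C@@H](OC(=O)/C(C)=C\C)[C@H](C)[C@@]1(C)CCC(=O)O
F6 | step 9 | N-acyl (4R)-4-benzyloxazolidin-2-one of F5 | CC(C)(C)[Si](C)(C)OC[C@@H]1CC[C@@H](OC(=O)/C(C)=C\C)[C@H](C)[C@@]1(C)CCC(=O)N2[C@H](Cc3ccccc3)COC2=O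
F7 | step 9 | (2S)-2-acetyl derivative of F6 (β-keto imide) | CC(C)(C)[Si](C)(C)OC[C@@H]1CC[C@@H](OC(=O)/C(C)=C\C)[C@H](C)[C@@]1(C)C[C@@H](C(C)=O)C(=O)N2[C@H](Cc3ccccc3)COC2=O
F8 | step 9 | (2S)-2-isopropenyl imide (ketone of F7 methylenated) | CC(C)(C)[Si](C)(C)OC[C@@H]1CC[C@@H](OC(=O)/C(C)=C\C)[C@H](C)[C@@]1(C)C[C@@H](C(C)=C)C(=O)N2[C@H](Cc3ccccc3)COC2=O
F9 | step 5 | (3S,4R)-4-({[tert-butyl(dimethyl)silyl]oxy}methyl)-2-[(dimethylamino)methyl]-3-ethenyl-3-methylcyclohexan-1-one (C2 epimers) | CC(C)(C)[Si](C)(C)OC[C@@H]1CCC(=O)C(CN(C)C)[C@@]1(C)C=C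
F10 | step 5 | trimethylammonium iodide of F9 | CC(C)(C)[Si](C)(C)OC[C@@H]1CCC(=O)C(C[N+](C)(C)C)[C@@]1(C)C=C.[I-]
F11 | step 5 | (3S,4R)-4-({[tert-butyl(dimethyl)silyl]oxy}methyl)-3-ethenyl-3-methyl-2-methylidenecyclohexan-1-one | CC(C)(C)[Si](C)(C)OC[C@@H]1CCC(=O)C(=C)[C@@]1(C)C=C
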